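The ester carbon chain is numbered C1 (ester carbonyl) to C10 throughout.

**Strategy.** The route rests on cutting the C2–C3 bond of the 3-hydroxydecanoate chain as an acetate aldol between octanal and the acetate of the fully substituted phenol. The ester oxygen sits on the benzene carbon flanked by the two ring methyl groups, so the ester is a 2,6-dimethylphenyl-type ester whose enolate equivalents resist ketene loss and self-condensation; the natural ester itself can therefore serve as the nucleophile. A catalytic enantioselective Mukaiyama aldol of its trimethylsilyl ketene acetal (catechol as acetonide, CHO as dimethyl acetal) with octanal forms the C2–C3 bond and the (R)-carbinol centre in one operation. The arene comes from 2,6-dimethylbenzoquinone by Thiele–Winter acetoxylation.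

Key step: step 6

Remark on the chemistry: the antipode of the titanium catalyst in step 6 is the one that directs the ketene acetal to the Si face of octanal (this face gives 3R). Which ligand antipode does this is not asserted here; it is to be fixed on a test scale by Mosher ester analysis of 11.

**Step 1**
Reactants: 1 2,6-dimethyl-1,4-benzoquinone
Product: 2 3,5-dimethylbenzene-1,2,4-triyl triacetate
Conditions: Ac2O, BF3·OEt2 (cat.), 40 °C
Reagents that add atoms: acetic anhydride CC(=O)OC(C)=O
Why: Thiele–Winter acetoxylation: the Lewis-acid-activated quinone accepts acetate at its only unsubstituted enone β-carbon (C3 and C5 are equivalent by symmetry), and aromatization with exhaustive acetylation should give a single triacetate regioisomer.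

**Step 2**
Reactants: 2 3,5-dimethylbenzene-1,2,4-triyl triacetate
Product: 4 2,2,4,6-tetramethyl-1,3-benzodioxol-5-ol, via 3,5-dimethylbenzene-1,2,4-triol 3 (not isolated)
Conditions: HCl (cat.), degassed MeOH, 50 °C, Ar; concentrate; then 2,2-dimethoxypropane, TsOH (cat.), toluene, reflux with removal of MeOH (4 Å MS), Ar
Reagents that add atoms: 2,2-dimethoxypropane COC(C)(C)OC
Why: Acid-catalysed transesterification frees the air-sensitive triol, and acid-catalysed ketal exchange can close a five-membered dioxole only across the two adjacent hydroxyls, so the phenol between the two methyl groups should stay free.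

**Step 3**
Reactants: 4 2,2,4,6-tetramethyl-1,3-benzodioxol-5-ol
Product: 5 6-hydroxy-2,2,5,7-tetramethyl-1,3-benzodioxole-4-carbaldehyde
Conditions: Cl2CHOMe, TiCl4, CH2Cl2, −78 → 0 °C; cold aqueous quench
Reagents that add atoms: dichloromethyl methyl ether COC(Cl)Cl; water O
Why: Rieche formylation, an electrophilic aromatic substitution that can only occur at the single unsubstituted ring carbon, which is activated by the ortho dioxole oxygen and the ortho and para methyl groups; low temperature and a cold quench limit Lewis-acid opening of the ketal.

**Step 4**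
Reactants: 5 6-hydroxy-2,2,5,7-tetramethyl-1,3-benzodioxole-4-carbaldehyde
Product: 7 7-(dimethoxymethyl)-2,2,4,6-tetramethyl-1,3-benzodioxol-5-yl acetate, via phenol dimethyl acetal 6 (not isolated)
Conditions: HC(OMe)3, PPTS (cat.), MeOH, rt; Et3N, concentrate; then Ac2O, Et3N, DMAP (cat.), CH2Cl2, 0 °C → rt
Reagents that add atoms: trimethyl orthoformate COC(OC)OC; methanol CO; acetic anhydride CC(=O)OC(C)=O
Why: Orthoformate-driven acetalization masks the formyl group against the base of step 5 and as a competing electrophile in step 6, and DMAP-catalysed acylation then esterifies the hindered phenol in the same flask, so the acid-sensitive acetal is not purified at the free-phenol stage.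

**Step 5**
Reactants: 7 7-(dimethoxymethyl)-2,2,4,6-tetramethyl-1,3-benzodioxol-5-yl acetate
Product: 8 1-{[7-(dimethoxymethyl)-2,2,4,6-tetramethyl-1,3-benzodioxol-5-yl]oxy}-1-(trimethylsilyloxy)ethene
Conditions: LDA, TMSCl (present during enolization), THF, −78 °C → rt; pentane, filtration, used crude
Reagents that add atoms: chlorotrimethylsilane C[Si](C)(C)Cl
Why: Kinetic ester enolization with LDA and in situ O-silylation should give the O-silyl ketene acetal; the two methyl groups ortho to the ester oxygen suppress ketene expulsion and Claisen self-condensation, as in hindered aryl ester enolate chemistry.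

**Step 6**
Reactants: 8 1-{[7-(dimethoxymethyl)-2,2,4,6-tetramethyl-1,3-benzodioxol-5-yl]oxy}-1-(trimethylsilyloxy)ethene; 9 octanal
Product: 11 7-(dimethoxymethyl)-2,2,4,6-tetramethyl-1,3-benzodioxol-5-yl (3R)-3-hydroxydecanoate, via trimethylsilyl ether 10 (not isolated)
Conditions: 9 (1.5 equiv), Ti(IV) catalyst (5 mol %) from Ti(OiPr)4, the Schiff base of 2-amino-2′-hydroxy-1,1′-binaphthyl and 3-bromo-5-tert-butylsalicylaldehyde (Si-face antipode) and 3,5-di-tert-butylsalicylic acid, Et2O, −10 °C; then PPTS (cat.), MeOH, 0 °C
Reagents that add atoms: none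
Why: Catalytic enantioselective Mukaiyama acetate aldol: the chiral Ti(IV) Lewis acid binds octanal, the terminal CH2 of ketene acetal 8 attacks the activated carbonyl through an open transition state, and silyl transfer shuttled by the salicylate ligand releases the TMS ether 10 and the catalyst. The closest known reaction type is the Ti(IV)/binaphthyl Schiff-base-catalysed addition of acetate O-silyl ketene acetals to aliphatic aldehydes, and aryl-ester-derived ketene acetals are established nucleophiles in the related boron-catalysed versions. No ring is closed. The new C3 stereocentre is set by the catalyst alone, through attack on the Si face of octanal, which corresponds to 3R because CH2CO2Ar outranks heptyl. The step needs chemoselectivity for octanal over the ring formyl carbon and a stable nucleophile: the dimethyl acetal removes the competing electrophile, and the two methyl groups flanking the ester oxygen protect the aryl ketene acetal from ketene loss and acyl transfer. Mild methanolysis should then remove only the TMS group, leaving the acetal and ketal in place.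

**Step 7**
Reactants: 11 7-(dimethoxymethyl)-2,2,4,6-tetramethyl-1,3-benzodioxol-5-yl (3R)-3-hydroxydecanoate
Product: 12 Penicipurate A, 3-formyl-4,5-dihydroxy-2,6-dimethylphenyl (3R)-3-hydroxydecanoate
Conditions: TFA/H2O (9:1), 0 °C → rt; pH 7 buffer work-up
Reagents that add atoms: water O
Why: Acid-catalysed hydrolysis of the dimethyl acetal and of the catechol isopropylidene ketal in a non-nucleophilic medium, which the hindered aryl ester and the β-hydroxy ester should tolerate; the C3 stereocentre is not involved.

**Compound list**
1 | 2,6-dimethyl-1,4-benzoquinone | CC1=CC(=O)C=C(C)C1=O | starting material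
2 | 3,5-dimethylbenzene-1,2,4-triyl triacetate | CC(=O)Oc1c(C)c(OC(C)=O)c(OC(C)=O)cc1C | intermediate
3 | 3,5-dimethylbenzene-1,2,4-triol | Oc1c(C)c(O)c(O)cc1C | intermediate
4 | 2,2,4,6-tetramethyl-1,3-benzodioxol-5-ol | Oc1c(C)c2OC(C)(C)Oc2cc1C | intermediate
5 | 6-hydroxy-2,2,5,7-tetramethyl-1,3-benzodioxole-4-carbaldehyde | Oc1c(C)c2OC(C)(C)Oc2c(C=O)c1C | intermediate
6 | 7-(dimethoxymethyl)-2,2,4,6-tetramethyl-1,3-benzodioxol-5-ol | Oc1c(C)c2OC(C)(C)Oc2c(C(OC)OC)c1C | intermediate
7 | 7-(dimethoxymethyl)-2,2,4,6-tetramethyl-1,3-benzodioxol-5-yl acetate | CC(=O)Oc1c(C)c2OC(C)(C)Oc2c(C(OC)OC)c1C | intermediate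
8 | 1-{[7-(dimethoxymethyl)-2,2,4,6-tetramethyl-1,3-benzodioxol-5-yl]oxy}-1-(trimethylsilyloxy)ethene | C=C(O[Si](C)(C)C)Oc1c(C)c2OC(C)(C)Oc2c(C(OC)OC)c1C | intermediate
9 | octanal | CCCCCCCC=O | starting material
10 | 7-(dimethoxymethyl)-2,2,4,6-tetramethyl-1,3-benzodioxol-5-yl (3R)-3-(trimethylsilyloxy)decanoate | CCCCCCC[C@@H](O[Si](C)(C)C)CC(=O)Oc1c(C)c2OC(C)(C)Oc2c(C(OC)OC)c1C | intermediate
11 | 7-(dimethoxymethyl)-2,2,4,6-tetramethyl-1,3-benzodioxol-5-yl (3R)-3-hydroxydecanoate | CCCCCCC[C@@H](O)CC(=O)Oc1c(C)c2OC(C)(C)Oc2c(C(OC)OC)c1C | intermediate
12 | Penicipurate A, 3-formyl-4,5-dihydroxy-2,6-dimethylphenyl (3R)-3-hydroxydecanoate | CCCCCCC[C@@H](O)CC(=O)Oc1c(C)c(O)c(O)c(C=O)c1C | target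

Total step count: 7. Longest linear sequence: 7 steps (1 → 12).

**Steps most likely to fail**

Step 6. The bulky, less nucleophilic aryl ketene acetal may slow the silyl-transfer turnover, so that a racemic background addition erodes the facial selectivity. The fallback makes the same C2–C3 bond without stereochemical demand and sets the centre afterwards. It sets out from 8, which is C-acylated with octanoyl chloride (CH2Cl2, 0 °C → rt) to give 7-(dimethoxymethyl)-2,2,4,6-tetramethyl-1,3-benzodioxol-5-yl 3-oxodecanoate F1. Noyori hydrogenation of this β-keto ester with a Ru–(R)-BINAP catalyst (H2, CH2Cl2/MeOH, 30–40 °C), the antipode known to deliver (R)-β-hydroxy esters, should return to 11.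

Step 3. The Lewis acid may open the dioxole ring during or after formylation, helped by chelation between the new formyl group and the neighbouring ring oxygen. The fallback introduces the formyl group before any ketal exists. It sets out from 2, which undergoes Rieche formylation (Cl2CHOMe, TiCl4, CH2Cl2, 0 °C → rt) at its only free ring position to give 6-formyl-3,5-dimethylbenzene-1,2,4-triyl triacetate F2. Acidic methanolysis (HCl, MeOH, Ar) then gives 2,3,5-trihydroxy-4,6-dimethylbenzaldehyde F3. Treatment with 2,2-dimethoxypropane and TsOH in MeOH/toluene should form the dioxole and the dimethyl acetal together, giving 6, which is acetylated as in the second stage of step 4 to reach 7.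

Step 7. Hydrolysis of the ketal next to the electron-poor formyl-bearing carbon may be slow enough that ester hydrolysis or β-elimination competes. The fallback stages the unmasking and opens the ketal under anhydrous chelation control instead of protic hydrolysis. It sets out from 11: PPTS in wet acetone (rt) hydrolyses only the acetal, giving 7-formyl-2,2,4,6-tetramethyl-1,3-benzodioxol-5-yl (3R)-3-hydroxydecanoate F4. BCl3 (CH2Cl2, −78 °C), bound between the formyl oxygen and the adjacent dioxole oxygen, then cleaves the ketal, and a buffered aqueous work-up should give 12.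

**Further compounds**
F1 | step 6 | 7-(dimethoxymethyl)-2,2,4,6-tetramethyl-1,3-benzodioxol-5-yl 3-oxodecanoate | CCCCCCCC(=O)CC(=O)Oc1c(C)c2OC(C)(C)Oc2c(C(OC)OC)c1C
F2 | step 3 | 6-formyl-3,5-dimethylbenzene-1,2,4-triyl triacetate | CC(=O)Oc1c(C)c(OC(C)=O)c(OC(C)=O)c(C=O)c1C
F3 | step 3 | 2,3,5-trihydroxy-4,6-dimethylbenzaldehyde | Oc1c(C)c(O)c(O)c(C=O)c1C
F4 | step 7 | 7-formyl-2,2,4,6-tetramethyl-1,3-benzodioxol-5-yl (3R)-3-hydroxydecanoate | CCCCCCC[C@@H](O)CC(=O)Oc1c(C)c2OC(C)(C)Oc2c(C=O)c1C
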